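The earlier runs and the new flask stem from a simulated flask from invented constants; noise was put on by code.

The target is a passing stop in the maple run: its reading rises to 30.9% at 0.417 min, then falls to 17.5% at 3.00 min, while the starting material keeps sinking.

| flask | starting material | partner | second substrate | remark | time |
|---|---|---|---|---|---|
| maple | 0.011 M (in portions, 2) | 1.5 equiv | 2 equiv | run made earlier; portions every 3.0 s |  |
| flask | 0.023 M (in portions, 2) | 1.50 equiv | 2.00 equiv | the portions of starting material follow each other after 3.0 s, the first at the start | 10 min |

maple run (percent of the starting material charged)

| time / min | starting material / % | target / % |
|---|---|---|
| 0.250 | 62.8 | 30.1 |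
| 0.417 | 58.2 | 30.9 |
| 0.667 | 53.1 | 27.6 |
| 1.00 | 51.8 | 23.7 |
| 2.00 | 43.2 | 18.1 |
| 3.00 | 38.5 | 17.5 |

(standard deviation of a reading: 1 percentage point)

- the reaction counts as stopped when no species that holds the starting material changes by six tenths of a point or more over the second half of the time

* which holds at 10 min: what has brought the reaction to rest, or that it has not come to rest (forward and back rates have come level / all of the starting material has reacted / it is still moving / the partner has run out first)
* share of the starting material used up at 10 min
* target at 10 min, in percent of the starting material charged
* isomer of the product at 10 min, in percent of the starting material charged

Two chemists read these runs. The first sees fast uptake of starting material, then target and isomer of the product trading both ways until forward and back rates come level. The second sees starting material in the maple run still drifting from 43.2% to 38.5% over the last minute, and expects the new flask to be still moving at 10 min.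

My own reckoning freezes one number. I count as isomer whatever is neither starting material nor target, so the maple readings give [isomer]/[target] of 1.03, 2.14 and 2.51 at one-minute steps. The gains shrink from step to step, and summing the gains still to come gives 2.71, a reading with the scatter in it. This is the rest ratio, [isomer]/[target] once forward and back rates are level, the mark of thermodynamic control. One molecule becomes one molecule, so I carry it unchanged from 0.011 M to 0.023 M. At rest the converted share then splits as target = conversion/(1 + ratio).

The forecast sides with the first chemist: forward and back rates have come level, 79% used up (70% to 90%), target 15% (9% to 21%), isomer 64% (48% to 76%), on the ground: “Relaxation takes about 2 min, so 10 min should reach rest”. Its numbers imply a ratio of 4.27, which differs from mine: on its conversion, my ratio gives target 21.3% and isomer 57.7%.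

The flask's answer on its ending is: forward and back rates have come level. It has 72.4% used up, target 18.6% and isomer 53.8%, a ratio of 2.89.

    target ⇌ isomer of the product (K = 2.90, k = 0.0200 /s)
    second substrate + partner ⇌ second product (K = 45.0 /M, k = 1.00 /M/s)
    starting material + partner ⇌ target (K = 65.0 /M, k = 4.30 /M/s)
    second substrate ⇌ dormant form (K = 1.40, k = 0.350 /s)

The first chemist's ending stands; the second chemist's view holds in this flask before 2.33 min, while conversion is more than 5% short of its value at the asked time. The rest ratio turns this flask's conversion into target 19.5%, against 18.6%; in the same flask with 0.600 equiv of partner, 39.5% used up becomes 10.6%, against 10.1%. This flask's slowest mode has a half-life of 0.791 min, shorter than the time, and over the second half its shares moved by 0.57 percentage points or less. Left until 100 min, this flask has its isomer at 53.9%, against 53.8% at 10 min.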